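96.0 is the number to carry, read from the midnight run at 60.0 min. Call f a substrate's fraction of its own charge still present, and count decades: the selectivity factor s is the decades lost by the left-handed substrate divided by the decades lost by the right-handed substrate. Both substrates pass through steps with the same partner and the same free catalyst, so those two divide out of the ratio, however they move in time.

| flask | left-handed substrate | right-handed substrate | gas | free catalyst | remark | time |
|---|---|---|---|---|---|---|
| summer | 0.20 M | 0.20 M | 26 mM (held) | 0.05 mol% | run made earlier |  |
| autumn | 0.20 M | 0.20 M | 26 mM (held) | 0.075 mol% | run made earlier |  |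
| midnight | 0.30 M | 0.30 M | 26 mM (held) | 0.1 mol% | run made earlier |  |
| flask | 0.20 M | 0.20 M | 26 mM (held) | 0.1 mol% |  | 2.5 h |

| run | time / min | right-handed substrate / % | left-handed substrate / % | left-handed product / % |
|---|---|---|---|---|
| summer | 12.0 | 49.8 | 33.3 | 17.0 |
| summer | 30.0 | 49.5 | 12.6 | 36.6 |
| summer | 60.0 | 48.3 | 1.2 | 48.7 |
| summer | 90.0 | 47.3 | 0.2 | 50.0 |
| autumn | 8.00 | 50.2 | 38.6 | 11.7 |
| autumn | 15.0 | 49.3 | 28.8 | 21.8 |
| autumn | 40.0 | 49.1 | 5.2 | 45.0 |
| autumn | 90.0 | 46.7 | 0.1 | 49.7 |
| midnight | 25.0 | 49.7 | 23.5 | 26.4 |
| midnight | 50.0 | 48.6 | 5.7 | 44.5 |
| midnight | 60.0 | 48.4 | 2.2 | 47.3 |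
| midnight | 90.0 | 46.9 | 0.3 | 49.8 |

(scatter of a reading: 0.3 percentage points)

- free catalyst is single-handed; left-handed substrate and right-handed substrate are mirror images of each other, charged as a racemate, each of them at the stated concentration
- at the start none of partner is dissolved
- the numbers in the tables scatter with a standard deviation of 0.3 percentage points
- candidate steps: 2 free catalyst <-> resting dimer; partner + free catalyst + left-handed substrate -> free catalyst + left-handed product; partner + free catalyst + right-handed substrate -> free catalyst + right-handed product; gas <-> partner; 2 free catalyst -> spent catalyst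

1. whether the excess of right-handed substrate over left-handed substrate among what is left of the two reaches 90% by 2.5 h (yes / no)
2. the highest excess of right-handed substrate over left-handed substrate among what is left of the two up to 2.5 h

You need two decade counts, one per substrate. The wanted excess means fL/fR = 0.0526, and fL = fR^s, so:

lg(fL/fR) = (s − 1)·lg fR = −1.28

fR = 96.9%, or 48.5% of both substrates charged

Each further decade of left-handed substrate then costs 2.37% of the right-handed substrate present at that moment. The summer run, with a smaller loading than the flask, stood at 95.2% excess by 60.0 min, earlier than the time allowed. My reckoning gives no figure for the end of the flask; the forecast does: yes, and >99.9%, on “All three runs reach 0.1–0.3% left-handed substrate by 90 min”.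

The flask gives yes and >99.9%. It reaches the wanted excess at 0.749 h, with 48.6% of both substrates charged left as right-handed substrate.

    2 free catalyst ⇌ resting dimer (K = 38000 L mol⁻¹, k = 160 L mol⁻¹ min⁻¹)
    partner + free catalyst + left-handed substrate → free catalyst + left-handed product (k = 1.10 × 10⁵ L² mol⁻² min⁻¹)
    partner + free catalyst + right-handed substrate → free catalyst + right-handed product (k = 1070 L² mol⁻² min⁻¹)
    gas ⇌ partner, rate k4*(csat - [partner]) (kL = 0.279 min⁻¹)
    2 free catalyst → spent catalyst (k = 46.0 L mol⁻¹ min⁻¹)

At 2.50 h, 87% of the right-handed charge remains in the flask, and s as read from the midnight run, with its scatter, gives an estimate of about 5.72 decades for the left-handed substrate below its charge.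

Readings and results are simulated from invented constants; scatter was added.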